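## Structural features

Acerosin (12) is a flavone: a benzene ring A fused to a 4-pyranone ring C, with the aryl ring B attached to C2 by a single bond. Ring A is fully substituted, with hydroxyls at C5 and C7, methoxy groups at C6 and C8, the carbon-bound fusion atom C4a and the oxygen-bound fusion atom C8a; ring B is a 3-hydroxy-4-methoxyphenyl group. The molecule is planar and achiral, so there are no stereocentres and no question of adjacent stereocentres. The fragile features are the electron-rich polyphenolic rings, which oxidise to quinones once the hydroxyls are free, the three methyl ethers that must survive while three hydroxyls are unmasked, and the acid-induced opening and reclosure of ring C (Wessely–Moser isomerisation) typical of 5-hydroxyflavones with oxygen at C6 and C8. The real difficulty is the pentaoxygenated ring A with its alternating OH/OMe pattern and the regiochemistry of closing ring C onto it. When ring C is opened at O1–C2, the ring A fragment has a mirror plane through C4a and C7, so the two ortho oxygens (future O1 and 5-OH) and the two methoxy carbons (C6 and C8) are equivalent, and ring closure or any Wessely–Moser shuffle can lead to one flavone only. The key step exploits C2, which is bonded only to C1' of ring B, to C3 and to O1: it is the second carbonyl carbon of a 1,3-diketone and can be supplied as carbon monoxide between a ring B halide and the methyl carbon (future C3) of a symmetric ring A acetophenone.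

## Logic of the disconnections

12 to 11. The O1–C2 bond is cut and water is added back across C2=C3, which opens the pyranone to a 1,3-diketone with C2 and C4 as carbonyls. Closure of such a diketone by an ortho hydroxyl is the most dependable flavone synthesis, and in 11 the two ortho hydroxyls are equivalent. Ring C and every regiochemical question disappear. The forward step must dehydrate under acid without touching the methyl ethers; the symmetry of ring A makes any ring-opening equilibrium degenerate.

11 to 10. Four O–H bonds are replaced by O–benzyl bonds. The preceding carbon–carbon bond formation runs through a strongly basic enolate and an acyl–palladium species, neither of which tolerates free phenols. One kind of protecting group on all four oxygens keeps ring A symmetric and allows a single hydrogenolysis. The demand is that benzylic C–O bonds are cleaved faster than the aryl ketones are reduced.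

10 to 5, 7 and 8. The C1'–C2 and C2–C3 bonds are cut: C2 with its oxygen becomes 8, ring B becomes 7, and ring A with C4 and C3 becomes 5. This is the most simplifying cut, since it divides 10 into two aromatic pieces of similar size and a one-carbon gas and creates C2 at the oxidation level the target needs. The demand is that enolate 9, made from 5, is acylated at carbon by the aroyl–palladium species from 7 and 8, ahead of O-acylation and of direct arylation. Two equivalents of base are budgeted because 10 is far more acidic than 5. As 5 has one enolisable position only, no regiochemical issue arises.

5 to 4. The aryl–acetyl bond (C4a–C4) is cut. 4 has a single ring hydrogen, flanked by two benzyloxy groups and strongly activated, so electrophilic acetylation can occur nowhere else. The demand is an acylating system mild enough to leave the benzyl ethers, especially those ortho to the new carbonyl, in place.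

4 to 3. The two aryl C–OMe bonds (future C6–O and C8–O) are cut back to C–Br. Halide-to-methoxide exchange is the shortest way to add two oxygens to a ring that already carries three. The demand is copper-mediated substitution at two positions each flanked by two benzyloxy groups, without reductive loss of bromine.

3 to 2. Two C–Br bonds are cut. The three ring positions of 2 are equivalent, so stoichiometry alone fixes how many are brominated, and the third is kept for the acetyl group.

2 to 1, and 7 to 6. O–benzyl bonds are cut, leading to two commercial phenols. For 1 the demand is O-alkylation in preference to C-alkylation; for 6 there is none beyond a routine etherification.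

## Other disconnections considered

Alternative 1: The cut is at C4–C4a and O1–C2, so ring C would be formed in one operation from a ring A phenol and a ring B ketoester. In the forward step, 2,4-dimethoxybenzene-1,3,5-triol A1 and ethyl 3-[3-(benzyloxy)-4-methoxyphenyl]-3-oxopropanoate A2 would be heated neat near 240 °C without catalyst. Loss of ethanol (probably through an aroylketene) would acylate the only free ring carbon of A1, and an ortho hydroxyl would then close onto the aryl ketone with loss of water to give 3'-O-benzylacerosin A3. Hydrogenolysis of A3 would give 12.
- In its favour: two bonds and ring C are formed at once. No palladium and no carbon monoxide are needed, which is better than the chosen plan on reagent hazard and cost. A1 has one ring C–H and the same mirror symmetry as 5, so regiochemistry is as unambiguous as in the chosen plan (equal). A1 should be available from 4 by hydrogenolysis.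
- Against it here: A1 is a free pentaoxygenated phenol, far more oxidation-prone than anything in the chosen route before step 7, and it would have to survive 240 °C. C-acylation at a carbon flanked by two hydroxyls competes with O-acylation and with attack of the ring on the ketone carbonyl of A2, the Pechmann mode, which would lead to a 4-arylcoumarin skeleton. The benzyl ether of ring B may not tolerate the temperature.
- Comparison: on structure the two plans use the same symmetry. On mechanism the chosen plan makes the diketone catalytically at 80 °C on a fully protected substrate and defers ring closure, trading one step for control. On step economy the counts are about equal: A1 costs one step beyond 4, A2 one or two steps from 7, and a final debenzylation remains.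

Alternative 2: The cut is at C4a–C5, so ring A would be built, not bought. In the forward step, 6-{(3E)-4-[3-(benzyloxy)-4-methoxyphenyl]-2-oxobut-3-en-1-yl}-4-hydroxy-3,5-dimethoxy-2H-pyran-2-one A4 would be opened by Mg(OMe)2 in methanol to a magnesium-chelated triketo ester. Its doubly activated methylene (future C4a) would attack the ester carbon that was the lactone carbonyl (future C5) in a Claisen closure, and enolisation would aromatise ring A. The product would be the chalcone (E)-3-[3-(benzyloxy)-4-methoxyphenyl]-1-(2,4,6-trihydroxy-3,5-dimethoxyphenyl)prop-2-en-1-one A5. Oxidative cyclisation of A5 (I2 in DMSO) would give A3, and hydrogenolysis would give 12.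
- In its favour: the pentaoxygenated ring appears with every oxygen in place, so the bromination and methoxylation of steps 2 and 3 are avoided. Ring A of A5 is again symmetric, so either ortho hydroxyl closes to the same flavone (equal to the chosen plan). The key step needs no transition metal and no toxic gas (better on that point).
- Against it here: A4 has no short preparation. Its two enol-ether methoxy groups and the cinnamoylmethyl side chain would need a linear sequence probably longer than the whole chosen route. The opened chain has further acidic C–H bonds at the methoxy-bearing carbons and an enone, so aldol-type closure onto the cinnamoyl carbonyl and conjugate addition of methoxide compete with the Claisen mode. The product is at the chalcone oxidation level, so a separate oxidation is needed, whereas carbon monoxide delivers C2 as a carbonyl (chosen plan better).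
- Comparison: the alternative relies on chelation-controlled folding of a polycarbonyl chain, which is harder to predict than the catalytic cycle of step 6, and it is clearly longer.

Alternative 3: The cut is at C2–C3 and C3–C4, so C3 would be inserted as a carbene into a five-membered ring. The benzofuranone 4,6-bis(benzyloxy)-2-[3-(benzyloxy)-4-methoxyphenyl]-5,7-dimethoxy-1-benzofuran-3(2H)-one A6 would be silylated to 4,6-bis(benzyloxy)-2-[3-(benzyloxy)-4-methoxyphenyl]-3-[(tert-butyldimethylsilyl)oxy]-5,7-dimethoxy-1-benzofuran A7. In the forward key step, dibromocarbene from bromoform and KOtBu would add to the electron-rich C2=C3 enol ether bond of A7. The dibromocyclopropane would open with loss of bromide and of the silyl group to give 5,7-bis(benzyloxy)-2-[3-(benzyloxy)-4-methoxyphenyl]-3-bromo-6,8-dimethoxy-4H-chromen-4-one A8. Hydrogenolysis would remove the C–Br bond and the three benzyl groups together to give 12.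
- In its favour: the pyranone arrives at the correct oxidation level without a cyclodehydration, so one step follows the key step against two in the chosen plan (better). No carbon monoxide is handled. Both plans add exactly one carbon atom in the key step (conceptually equal).
- Against it here: making A6 requires one of the three ring A oxygens to be differentiated from the other two early on, so the symmetry is spent before the key step and a selective protection enters. A6 is a 2-aryl-benzofuran-3-one, a class that oxidises readily at C2. The bromine is installed only to be removed. KOtBu can cleave the silyl enol ether before the carbene arrives.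
- Comparison: the several steps to A6 make the route longer overall, and the one-carbon unit of the chosen plan carries no waste atoms.

Key step: step 6

Assumption: 10 and 11 are written as diketo tautomers; both should exist largely as chelated enols, and 11 may equilibrate with its cyclic hemiketal, which does not affect the route.
Consistency check: in 7 the bromine is para to the methoxy group and meta to the benzyloxy group, as C1' of 12 requires, and in 5 the acetyl group lies between two benzyloxy groups with the methoxy groups meta to it, so 5, 7 and 10 map onto 12 with no change of substitution pattern.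

## Steps

Step 1
Reactants: 1 phloroglucinol (benzene-1,3,5-triol)
Product: 2 1,3,5-tris(benzyloxy)benzene
Conditions: BnBr (3.3 equiv), K2CO3 (4.5 equiv), DMF, rt → 50 °C, Ar
Reagents that add atoms: benzyl bromide, BrCc1ccccc1
Why: Threefold Williamson ether synthesis; a weak base in a dipolar aprotic solvent at low temperature favours attack through phenoxide oxygen, and C-benzylated by-products, the usual side products with phloroglucinol, should be removable by crystallisation of the symmetric ether 2.

Step 2
Reactants: 2 1,3,5-tris(benzyloxy)benzene
Product: 3 1,3,5-tris(benzyloxy)-2,4-dibromobenzene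
Conditions: NBS (2.05 equiv), CH2Cl2, −20 → 0 °C, dark
Reagents that add atoms: N-bromosuccinimide, O=C1CCC(=O)N1Br
Why: Electrophilic aromatic bromination; the three ring C–H positions of 2 are equivalent and each is ortho/para to three alkoxy groups, so two equivalents can give one dibromide only, and each bromine slows the next substitution enough to stop before the third.

Step 3
Reactants: 3 1,3,5-tris(benzyloxy)-2,4-dibromobenzene
Product: 4 1,3,5-tris(benzyloxy)-2,4-dimethoxybenzene
Conditions: NaOMe (10 equiv, 25 wt % in MeOH), CuBr (0.3 equiv), DMF, 110 °C, Ar
Reagents that add atoms: sodium methoxide, [Na+].[O-]C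
Why: Ullmann-type copper-catalysed methoxylation of aryl bromides, with a monovalent copper methoxide as the active species; the two bromides are equivalent and benzyl ethers are inert to methoxide.

Step 4
Reactants: 4 1,3,5-tris(benzyloxy)-2,4-dimethoxybenzene
Product: 5 1-[2,4,6-tris(benzyloxy)-3,5-dimethoxyphenyl]ethan-1-one
Conditions: AcOH (3 equiv) premixed with (CF3CO)2O (2 equiv), CH2Cl2, 0 °C → rt
Reagents that add atoms: acetic acid, CC(=O)O
Why: Friedel–Crafts acylation by acetyl trifluoroacetate formed in the flask; the only ring C–H of 4 is ortho to two and para to one benzyloxy group, so the site is fixed, and the absence of a chelating metal Lewis acid spares the benzyl ethers ortho to the new carbonyl.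

Step 5
Reactants: 6 5-bromo-2-methoxyphenol
Product: 7 2-(benzyloxy)-4-bromo-1-methoxybenzene
Conditions: BnBr (1.1 equiv), K2CO3 (1.5 equiv), acetone, reflux
Reagents that add atoms: benzyl bromide, BrCc1ccccc1
Why: Williamson etherification of a simple phenol; the aryl bromide is inert under these conditions.

Step 6
Reactants: 5 1-[2,4,6-tris(benzyloxy)-3,5-dimethoxyphenyl]ethan-1-one; 7 2-(benzyloxy)-4-bromo-1-methoxybenzene; 8 carbon monoxide
Product: 10 1-[3-(benzyloxy)-4-methoxyphenyl]-3-[2,4,6-tris(benzyloxy)-3,5-dimethoxyphenyl]propane-1,3-dione, via sodium enolate 9 (not isolated)
Conditions: NaN(SiMe3)2 (2.1 equiv), THF, 0 °C → rt; then 7 (1.3 equiv), Pd(dba)2 (5 mol %), Xantphos (6 mol %), CO (1 atm), THF/dioxane, 80 °C; aq. HCl work-up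
Reagents that add atoms: none
Why: NaN(SiMe3)2 converts 5, whose only acidic C–H bonds are those of the methyl group, into sodium enolate 9. Zerovalent palladium bound to Xantphos inserts into the C–Br bond of 7, CO migrates into the aryl–palladium bond to give an aroyl complex of divalent palladium, 9 displaces bromide, and C–C reductive elimination forms the C1'–C2 and C2–C3 bonds of 10 and returns zerovalent palladium. The closest known reaction type is the palladium-catalysed carbonylative α-arylation of aryl methyl ketones with aryl halides to 1,3-diketones. No ring is closed and no stereocentre is created. The selectivity needed is C-acylation over O-acylation and over direct α-arylation without CO: the CO atmosphere makes insertion faster than enolate transfer to the aryl complex, the wide bite angle of Xantphos speeds reductive elimination from the acyl complex, and any enol ester formed can still pass its aroyl group to 9. The second equivalent of base deprotonates 10 as it forms, and this diketonate is the thermodynamic sink that protects the product from further acylation. The substrate helps, since the two ortho benzyloxy groups shield the carbonyl of 5 from self-aldol addition, every ring A oxygen is capped so that no phenoxide competes for the acyl complex, and 7 has no second halide. Only 1 atm of CO and 80 °C are used because oxidative addition of the electron-rich bromide 7 is the slow step and is retarded by excess CO.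

Step 7
Reactants: 10 1-[3-(benzyloxy)-4-methoxyphenyl]-3-[2,4,6-tris(benzyloxy)-3,5-dimethoxyphenyl]propane-1,3-dione
Product: 11 1-(3-hydroxy-4-methoxyphenyl)-3-(2,4,6-trihydroxy-3,5-dimethoxyphenyl)propane-1,3-dione
Conditions: H2 (1 atm), Pd/C (10 wt % Pd), EtOAc/MeOH, rt; crude product kept under Ar and used directly
Reagents that add atoms: none
Why: Heterogeneous hydrogenolysis of four aryl benzyl ethers; methyl ethers are untouched, and the enolised, hydrogen-bonded diketone carbonyls should be reduced far more slowly than benzylic C–O bonds at 1 atm and room temperature.

Step 8
Reactants: 11 1-(3-hydroxy-4-methoxyphenyl)-3-(2,4,6-trihydroxy-3,5-dimethoxyphenyl)propane-1,3-dione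
Product: 12 acerosin, 5,7-dihydroxy-2-(3-hydroxy-4-methoxyphenyl)-6,8-dimethoxy-4H-chromen-4-one
Conditions: H2SO4 (cat.), AcOH, 95 °C, Ar
Reagents that add atoms: none
Why: Acid-catalysed cyclodehydration of an ortho-hydroxyaryl 1,3-diketone, the closing stage of a Baker–Venkataraman-type flavone synthesis: an ortho hydroxyl adds to the ring B carbonyl (6-exo-trig) and the cyclic hemiketal loses water to the 4-pyranone. The two ortho hydroxyls of 11 are equivalent and C6 and C8 carry the same group, so only 12 can form and Wessely–Moser opening and reclosure is degenerate.

## Compound list

1 | phloroglucinol (benzene-1,3,5-triol) | Oc1cc(O)cc(O)c1 | starting material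
2 | 1,3,5-tris(benzyloxy)benzene | C(Oc1cc(OCc2ccccc2)cc(OCc2ccccc2)c1)c1ccccc1 | intermediate
3 | 1,3,5-tris(benzyloxy)-2,4-dibromobenzene | Brc1c(OCc2ccccc2)cc(OCc2ccccc2)c(Br)c1OCc1ccccc1 | intermediate
4 | 1,3,5-tris(benzyloxy)-2,4-dimethoxybenzene | COc1c(OCc2ccccc2)cc(OCc2ccccc2)c(OC)c1OCc1ccccc1 | intermediate
5 | 1-[2,4,6-tris(benzyloxy)-3,5-dimethoxyphenyl]ethan-1-one | CC(=O)c1c(OCc2ccccc2)c(OC)c(OCc2ccccc2)c(OC)c1OCc1ccccc1 | intermediate
6 | 5-bromo-2-methoxyphenol | COc1ccc(Br)cc1O | starting material
7 | 2-(benzyloxy)-4-bromo-1-methoxybenzene | COc1ccc(Br)cc1OCc1ccccc1 | intermediate
8 | carbon monoxide | [C-]#[O+] | starting material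
9 | sodium 1-[2,4,6-tris(benzyloxy)-3,5-dimethoxyphenyl]ethen-1-olate (sodium enolate of 5) | [Na+].[O-]C(=C)c1c(OCc2ccccc2)c(OC)c(OCc2ccccc2)c(OC)c1OCc1ccccc1 | intermediate (not isolated)
10 | 1-[3-(benzyloxy)-4-methoxyphenyl]-3-[2,4,6-tris(benzyloxy)-3,5-dimethoxyphenyl]propane-1,3-dione | COc1ccc(C(=O)CC(=O)c2c(OCc3ccccc3)c(OC)c(OCc3ccccc3)c(OC)c2OCc2ccccc2)cc1OCc1ccccc1 | intermediate
11 | 1-(3-hydroxy-4-methoxyphenyl)-3-(2,4,6-trihydroxy-3,5-dimethoxyphenyl)propane-1,3-dione | COc1ccc(C(=O)CC(=O)c2c(O)c(OC)c(O)c(OC)c2O)cc1O | intermediate
12 | acerosin, 5,7-dihydroxy-2-(3-hydroxy-4-methoxyphenyl)-6,8-dimethoxy-4H-chromen-4-one | COc1ccc(-c2cc(=O)c3c(O)c(OC)c(O)c(OC)c3o2)cc1O | target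

## Step count and least certain steps

Total: 8 steps. Longest linear sequence: 7 steps (steps 1, 2, 3, 4, 6, 7 and 8, from 1 to 12); step 5 is a one-step branch.

Step 6 (key step). The most likely failures are slow oxidative addition of the electron-rich bromide under CO with gradual catalyst deactivation, interception of the aroyl–palladium intermediate by the surplus silylamide base in place of the enolate, and direct α-arylation if CO is depleted. The fallback keeps carbon monoxide as the source of C2 but separates carbonylation from C–C bond formation. It sets out from 7 and 5 and returns at 10. Methoxycarbonylation of 7 (Pd(OAc)2, Xantphos, CO 1 atm, MeOH, Et3N, 70 °C) would give methyl 3-(benzyloxy)-4-methoxybenzoate F1. A crossed Claisen condensation of 5 with F1 (NaH, THF, reflux), the classical diketone route to flavones, would then deliver 10.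

Step 4. The acidic medium may cause loss or migration of benzyl groups on the very electron-rich ring, trifluoroacetylation may compete with acetylation, and the arene may be oxidised. The fallback sets out from 4 and returns at 5. Bromination of the last ring position (NBS, CH2Cl2, 0 °C) would give 1,3,5-tris(benzyloxy)-2-bromo-4,6-dimethoxybenzene F2. Bromine–lithium exchange (n-BuLi, THF, −78 °C) would give [2,4,6-tris(benzyloxy)-3,5-dimethoxyphenyl]lithium F3, and acylation of F3 with N-methoxy-N-methylacetamide at −78 °C would give 5 with no acid present at any stage.

Step 3. Reductive loss of bromine (methoxide acting as a hydride source at copper) and a stalled second substitution at the doubly flanked positions are the main dangers. The fallback sets out from 3 and returns at 4. Palladium-catalysed hydroxylation (Pd2(dba)3, tBuXPhos, KOH, dioxane/H2O, 100 °C) would give 2,4,6-tris(benzyloxy)benzene-1,3-diol F4; hydroxide has no β-hydrogen, so this reduction pathway is closed. Immediate O-methylation of F4 (MeI, K2CO3, acetone) would give 4.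

Step 1. C-benzylation of the ambident phloroglucinol anion can compete with O-alkylation and lower the efficiency of the first step. The fallback sets out from 1 and returns at 2. Acetylation (Ac2O, pyridine) would give benzene-1,3,5-triyl triacetate F5. Treatment of F5 with BnCl and NaH in DMF containing a trace of water (0 °C → rt) would release and benzylate one phenoxide at a time, so the polyanion that undergoes C-alkylation never accumulates.

Step 7. Over-reduction of the aryl ketone carbonyls, stalling before the last hindered benzyl ether is cleaved, and air oxidation of the polyphenol during handling are possible. The fallback sets out from 10 and returns at 11 and makes no new compound (F0). It is a Lewis-acid debenzylation with BCl3 and pentamethylbenzene as cation scavenger (CH2Cl2, −78 °C, MeOH quench), conditions under which aryl methyl ethers that are not ortho to a carbonyl should persist.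

## Further compounds

F1 | step 6 | methyl 3-(benzyloxy)-4-methoxybenzoate | COC(=O)c1ccc(OC)c(OCc2ccccc2)c1
F2 | step 4 | 1,3,5-tris(benzyloxy)-2-bromo-4,6-dimethoxybenzene | COc1c(OCc2ccccc2)c(Br)c(OCc2ccccc2)c(OC)c1OCc1ccccc1
F3 | step 4 | [2,4,6-tris(benzyloxy)-3,5-dimethoxyphenyl]lithium | [Li]c1c(OCc2ccccc2)c(OC)c(OCc2ccccc2)c(OC)c1OCc1ccccc1
F4 | step 3 | 2,4,6-tris(benzyloxy)benzene-1,3-diol | Oc1c(OCc2ccccc2)cc(OCc2ccccc2)c(O)c1OCc1ccccc1
F5 | step 1 | benzene-1,3,5-triyl triacetate | CC(=O)Oc1cc(OC(C)=O)cc(OC(C)=O)c1
F0 | step 7 | none | none
A1 | alternative 1 | 2,4-dimethoxybenzene-1,3,5-triol | COc1c(O)cc(O)c(OC)c1O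
A2 | alternative 1 | ethyl 3-[3-(benzyloxy)-4-methoxyphenyl]-3-oxopropanoate | CCOC(=O)CC(=O)c1ccc(OC)c(OCc2ccccc2)c1
A3 | alternative 1 | 3'-O-benzylacerosin, 2-[3-(benzyloxy)-4-methoxyphenyl]-5,7-dihydroxy-6,8-dimethoxy-4H-chromen-4-one | COc1ccc(-c2cc(=O)c3c(O)c(OC)c(O)c(OC)c3o2)cc1OCc1ccccc1
A4 | alternative 2 | 6-{(3E)-4-[3-(benzyloxy)-4-methoxyphenyl]-2-oxobut-3-en-1-yl}-4-hydroxy-3,5-dimethoxy-2H-pyran-2-one | COc1ccc(/C=C/C(=O)Cc2oc(=O)c(OC)c(O)c2OC)cc1OCc1ccccc1
A5 | alternative 2 | (E)-3-[3-(benzyloxy)-4-methoxyphenyl]-1-(2,4,6-trihydroxy-3,5-dimethoxyphenyl)prop-2-en-1-one | COc1ccc(/C=C/C(=O)c2c(O)c(OC)c(O)c(OC)c2O)cc1OCc1ccccc1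
A6 | alternative 3 | 4,6-bis(benzyloxy)-2-[3-(benzyloxy)-4-methoxyphenyl]-5,7-dimethoxy-1-benzofuran-3(2H)-one (racemic) | COc1ccc(C2Oc3c(OC)c(OCc4ccccc4)c(OC)c(OCc4ccccc4)c3C2=O)cc1OCc1ccccc1
A7 | alternative 3 | 4,6-bis(benzyloxy)-2-[3-(benzyloxy)-4-methoxyphenyl]-3-[(tert-butyldimethylsilyl)oxy]-5,7-dimethoxy-1-benzofuran | COc1ccc(-c2oc3c(OC)c(OCc4ccccc4)c(OC)c(OCc4ccccc4)c3c2O[Si](C)(C)C(C)(C)C)cc1OCc1ccccc1
A8 | alternative 3 | 5,7-bis(benzyloxy)-2-[3-(benzyloxy)-4-methoxyphenyl]-3-bromo-6,8-dimethoxy-4H-chromen-4-one | COc1ccc(-c2oc3c(OC)c(OCc4ccccc4)c(OC)c(OCc4ccccc4)c3c(=O)c2Br)cc1OCc1ccccc1
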